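**Plan**

- Retrosynthesis: the phenol is freed from its acetate last. Before that the C2'–Br and C4'–Br bonds of ring B are cut, then acetyl is exchanged for methyl on O1, the O–C1' aryl ether bond is cut, and the three C–Br bonds of ring A are cut, which leads back to guaiacol.
- Enabling feature: ring B carries bromine only at C2' and C4', ortho and para to the ether oxygen on C1'. These are the carbons an aryloxy group activates towards electrophiles, while ring A (Br on C3, C4, C5, acetoxy on C1) is electron-poor.
- Forward order: ring A is brominated first, the diaryl ether C–O bond is made by phenyl transfer from an iodonium salt, OMe is traded for OAc, ring B is dibrominated, and the acetate is removed.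
- Both benzene rings are purchased and no ring is closed. The target has no stereocentre, so no stereochemistry has to be introduced.

Key step: step 5

Remark: the target is achiral (no stereocentre, freely rotating diaryl ether axis), so the request for a single enantiomer needs no stereocontrol.

**Route**

Step 1
Reactants: 1 guaiacol (2-methoxyphenol)
Product: 4 2,3,4-tribromo-6-methoxyphenol (4,5,6-tribromoguaiacol), via 4-bromo-2-methoxyphenol 2 (not isolated), via 4,5-dibromo-2-methoxyphenol 3 (not isolated)
Conditions: Br2 (3.05 equiv), AcOH, 10 °C → rt; aq. NaHSO3 quench; recrystallisation
Reagents that add atoms: bromine, BrBr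
Why: Electrophilic aromatic bromination of an activated phenol, in which OH directs to C4 (para) and C6 (ortho) and OMe to C5 (para), so the only carbon left as C–H should be C3, the least activated position (ortho to OMe only, meta to OH); the order in which C5 and C6 react does not change the tribromide formed.

Step 2
Reactants: 4 2,3,4-tribromo-6-methoxyphenol; 5 diphenyliodonium triflate
Product: 7 1,2,3-tribromo-5-methoxy-4-phenoxybenzene, via potassium 2,3,4-tribromo-6-methoxyphenoxide 6 (not isolated)
Conditions: t-BuOK (1.1 equiv), THF, 0 °C; then 5 (1.2 equiv), rt → 40 °C
Reagents that add atoms: diphenyliodonium triflate (5), [O-]S(=O)(=O)C(F)(F)F.c1ccc(cc1)[I+]c1ccccc1 (phenyl group); potassium tert-butoxide, CC(C)(C)[O-].[K+] (its potassium sits in intermediate 6 only)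
Why: Metal-free O-arylation of a phenoxide with a diaryliodonium salt (ligand exchange at iodine(III) followed by ligand coupling), a reaction known to accept di-ortho-substituted and halogenated phenols, and with no transition metal present the three C–Br bonds should stay intact.

Step 3
Reactants: 7 1,2,3-tribromo-5-methoxy-4-phenoxybenzene
Product: 9 3,4,5-tribromo-2-phenoxyphenol, via dibromo(3,4,5-tribromo-2-phenoxyphenoxy)borane 8 (not isolated)
Conditions: BBr3 (1.5 equiv), CH2Cl2, −78 °C → rt; then H2O, 0 °C
Reagents that add atoms: boron tribromide, BrB(Br)Br (its boron and bromine sit in intermediate 8 only; none stays in 9)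
Why: Boron tribromide demethylation of an aryl methyl ether, in which bromide attacks the methyl carbon of the O–B complex; the diaryl ether has no sp3 C–O bond to cleave and the aryl bromides are inert.

Step 4
Reactants: 9 3,4,5-tribromo-2-phenoxyphenol
Product: 10 3,4,5-tribromo-2-phenoxyphenyl acetate
Conditions: Ac2O (1.5 equiv), pyridine, DMAP (5 mol %), CH2Cl2, rt
Reagents that add atoms: acetic anhydride, CC(=O)OC(C)=O
Why: DMAP-catalysed O-acylation of a phenol, which converts the strongly activating hydroxyl on ring A into a weakly donating acetoxy group before the bromination.

Step 5
Reactants: 10 3,4,5-tribromo-2-phenoxyphenyl acetate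
Product: 12 3,4,5-tribromo-2-(2,4-dibromophenoxy)phenyl acetate, via 3,4,5-tribromo-2-(4-bromophenoxy)phenyl acetate 11 (not isolated)
Conditions: Br2 (2.1 equiv), FeBr3 (5 mol %), CH2Cl2, 0 °C → rt, dark; aq. Na2S2O3 quench
Reagents that add atoms: bromine, BrBr
Why: This is an electrophilic aromatic substitution through arenium ions by Lewis-acid-polarised bromine on the phenoxy ring, the classical halogenation of an aryl ether and the way diphenyl ether itself is taken to its 2,4-bromides. The ether oxygen is flanked on ring A by OAc and Br, so ring A is twisted out of conjugation and the oxygen lone pair feeds ring B, which should make C4' and then C2' the most nucleophilic carbons; the first bromine is expected para (11) and the second ortho (12). No ring is closed and no stereocentre arises. The step needs ring selectivity, and this is secured by the three bromines on ring A and by the acetoxy group in place of a free hydroxyl, which leave its only C–H (C6) far less reactive than ring B. It also needs to stop at two bromines, which is secured by the stoichiometry and by C6' of 12 being meta to both new bromines and therefore much slower to react than C2' of 11.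

Step 6
Reactants: 12 3,4,5-tribromo-2-(2,4-dibromophenoxy)phenyl acetate
Product: 13 3,4,5-tribromo-2-(2,4-dibromophenoxy)phenol
Conditions: HCl (0.1 equiv, as 1.25 M solution in MeOH), MeOH, 40 °C
Reagents that add atoms: none
Why: Acid-catalysed transesterification (methanolysis) of an aryl acetate, which should release the phenol without forming a phenoxide and leaves the aryl bromides and the diaryl ether untouched.

**Compound list**

1 | guaiacol (2-methoxyphenol) | COc1ccccc1O | starting material
2 | 4-bromo-2-methoxyphenol | COc1cc(Br)ccc1O | intermediate
3 | 4,5-dibromo-2-methoxyphenol | COc1cc(Br)c(Br)cc1O | intermediate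
4 | 2,3,4-tribromo-6-methoxyphenol (4,5,6-tribromoguaiacol) | COc1cc(Br)c(Br)c(Br)c1O | intermediate
5 | diphenyliodonium triflate | [O-]S(=O)(=O)C(F)(F)F.c1ccc(cc1)[I+]c1ccccc1 | starting material
6 | potassium 2,3,4-tribromo-6-methoxyphenoxide | COc1cc(Br)c(Br)c(Br)c1[O-].[K+] | intermediate
7 | 1,2,3-tribromo-5-methoxy-4-phenoxybenzene | COc1cc(Br)c(Br)c(Br)c1Oc1ccccc1 | intermediate
8 | dibromo(3,4,5-tribromo-2-phenoxyphenoxy)borane | BrB(Br)Oc1cc(Br)c(Br)c(Br)c1Oc1ccccc1 | intermediate
9 | 3,4,5-tribromo-2-phenoxyphenol | Oc1cc(Br)c(Br)c(Br)c1Oc1ccccc1 | intermediate
10 | 3,4,5-tribromo-2-phenoxyphenyl acetate | CC(=O)Oc1cc(Br)c(Br)c(Br)c1Oc1ccccc1 | intermediate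
11 | 3,4,5-tribromo-2-(4-bromophenoxy)phenyl acetate | CC(=O)Oc1cc(Br)c(Br)c(Br)c1Oc1ccc(Br)cc1 | intermediate
12 | 3,4,5-tribromo-2-(2,4-dibromophenoxy)phenyl acetate | CC(=O)Oc1cc(Br)c(Br)c(Br)c1Oc1ccc(Br)cc1Br | intermediate
13 | 3,4,5-tribromo-2-(2,4-dibromophenoxy)phenol | Oc1cc(Br)c(Br)c(Br)c1Oc1ccc(Br)cc1Br | target

**Count**

Total steps: 6. Longest linear sequence: 6 steps (1 → 13).

**Steps most likely to fail**

Step 5. The second bromination of ring B may be slow enough that substitution at C6' or on ring A starts to compete, or the acetate may be lost under the hydrogen bromide formed, after which ring A would brominate; either process would give polybromide mixtures that are hard to separate. The fallback brings ring B in already dibrominated and so avoids any late halogenation. It sets out from 4: 1,3-dibromobenzene is condensed with iodyl sulfate (I2, KIO3, H2SO4) and the salt is precipitated with chloride to give bis(2,4-dibromophenyl)iodonium chloride F1. The potassium phenoxide of 4 (t-BuOK, THF) is arylated with this salt at 40–60 °C to give 1,2,3-tribromo-4-(2,4-dibromophenoxy)-5-methoxybenzene F2. Demethylation of this ether with BBr3 in CH2Cl2 comes back to the route at 13.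

Step 2. The phenoxide of 4 is electron-poor and flanked by OMe and Br, so aryl transfer from iodine may be slow and the iodonium salt may decompose before it couples. The fallback changes the electrophile to benzyne: starting from 4, treatment with 2-(trimethylsilyl)phenyl triflate and CsF in MeCN at rt generates benzyne, to which the phenoxide adds, and protonation of the aryl anion gives the phenyl ether. This returns to the route at 7 and makes no compound outside the list (F0).

Step 1. The bromination may not stop cleanly at three bromines (further substitution at C3, or oxidation of the electron-rich phenol), so the tribromide could be contaminated by under- and over-brominated material. The fallback divides the halogenation into two controlled stages: starting from 1, two equivalents of NBS in MeCN should give the dibromide 3, which is isolated and crystallised. The last bromine is then delivered ortho to the hydroxyl by the amine-mediated ortho-bromination of phenols (NBS, catalytic i-Pr2NH, CH2Cl2), rejoining the route at 4. No compound outside the list is made (F0).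

**Further compounds**

F1 | step 5 | bis(2,4-dibromophenyl)iodonium chloride | [Cl-].Brc1ccc([I+]c2ccc(Br)cc2Br)c(Br)c1
F2 | step 5 | 1,2,3-tribromo-4-(2,4-dibromophenoxy)-5-methoxybenzene | COc1cc(Br)c(Br)c(Br)c1Oc1ccc(Br)cc1Br
F0 | step 2 | none | none
F0 | step 1 | none | none
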